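The data are simulated with made-up constants, noise included.

Read Monday's flask at 1.0 d and Wednesday's at 4.0 d. The recipe is the same, so the reading time is the one thing that differs.

| flask | solid substrate | partner | remark | time |
|---|---|---|---|---|
| epsilon | 34 mM | 25.2 mM | run made earlier |  |
| zeta | 53 mM | 25.2 mM | run made earlier |  |
| eta | 24 mM | 13 mM | run made earlier |  |
| Monday's | 24 mM | 25.2 mM |  | 1.0 d |
| Wednesday's | 24 mM | 25.2 mM |  | 4.0 d |

| epsilon: time / d | epsilon: target / % | zeta: time / d | zeta: target / % | eta: time / d | eta: target / % |
|---|---|---|---|---|---|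
| 0.250 | 0.4 | 0.625 | 2.0 | 0.250 | 0.5 |
| 0.833 | 4.5 | 1.25 | 4.4 | 0.833 | 4.3 |
| 1.67 | 8.9 | 2.08 | 6.9 | 1.67 | 7.5 |
| 2.50 | 11.4 | 2.50 | 7.0 | 2.50 | 9.0 |
| 3.00 | 11.7 | 3.00 | 8.1 | 3.00 | 9.9 |

(standard deviation of a reading: 0.5 percentage points)

- which of the two ends with the higher amount of target, in percent of the solid substrate charged ("neither" if they lie within 2 percentage points) (Monday's / Wednesday's / neither)
- target at the end, in percent of the solid substrate charged, Monday's
- target at the end, in percent of the solid substrate charged, Wednesday's

- solid, in amounts per volume of the solution: solid substrate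
- at the start none of the solid substrate is in solution
- what has only dissolved of solid substrate counts as not reacted

Convert the last readings to the partner yield: target as a fraction of the partner charged. At 3.00 d, epsilon reads 15.8%, zeta 17.0% and eta 18.3%. Yet solid substrate ranges from 24 mM to 53 mM, and partner from 13 mM to 25.2 mM. So treat the partner yield as a curve in time, and multiply it by partner charge over solid charge to get the percentage asked.

Use epsilon, whose solid charge of 34 mM is closer to 24 mM than zeta's is. Now set up two extremes for Wednesday's. If the curve goes flat after the last reading, the partner yield stays at 15.8%, which gives 16.6% of the solid. If it runs straight on at its late pace, it reaches 18.6%, which gives 19.6%. Epsilon's pace is already falling, so expect the flask between them.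

Take the middle as the partner yield at 4.0 d, 17.2%, which gives 18.1%. For Monday's, interpolate epsilon to 7.26%, which gives 7.62%. Wednesday's ends higher by more than the margin.

The forecast, reckoned its own way, says Wednesday's, with 7.7% for Monday's and 19% for Wednesday's, holding that “the solution stays saturated, or nearly so”.

The flask gives 8.08% for Monday's and 17.1% for Wednesday's, so Wednesday's ends higher.

    starting material + partner ⇌ intermediate A (K = 16.0 L mol⁻¹, k = 0.0110 L mol⁻¹ s⁻¹)
    starting material + partner → intermediate B (k = 8.70 × 10⁻⁴ L mol⁻¹ s⁻¹)
    intermediate B → intermediate C (k = 6.10 × 10⁻⁵ s⁻¹)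
    intermediate A → target (k = 1.50 × 10⁻⁵ s⁻¹)
    intermediate C ⇌ intermediate D (K = 0.720, k = 1.40 × 10⁻⁵ s⁻¹)
    partner + intermediate D → side product (k = 0.00130 L mol⁻¹ s⁻¹)
    solid substrate ⇌ starting material, rate k7*(cs7 - [starting material]) while solid is left; crystals form when [starting material] > cs7 (solubility = 9.10 mM, k = 5.40 × 10⁻⁵ s⁻¹)

Wednesday's partner yield comes to 16.3%, against the 17.2% reckoned. Now take the neighbouring flask: Wednesday's recipe with 60 mM of solid substrate, so 0.420 equiv of partner. In the neighbouring flask, the same 17.2% gives 7.23% of that charge. The neighbouring flask gives 7.10%, a partner yield of 16.9%. At 4.00 d the neighbouring flask still holds 51.5% of its solid substrate, and its partner stands at 2.5% of its own charge.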